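## Structural features

The target is a C26 heptapropionate. It has two fully substituted 4H-pyran-4-one rings, ring A (6-ethyl-3,5-dimethyl) and ring B (3,5-dimethyl-6-pentyl), each bonded through its C2 to a methine carbon (C4' and C2') of a central pentan-3-one chain C1'–C5'. The stereocentres C2' and C4' stand 1,3 to each other across the C3' ketone and are both R, so the molecule is pseudo-C2-symmetric; the halves differ only in the remote ethyl and pentyl groups. Each methine hydrogen is flanked by the ketone and by C2 of a pyranone, the β-carbon of a vinylogous ester, so it is about as acidic as a 1,3-dicarbonyl C–H and any base epimerises it towards the meso-like R,S isomer and the enantiomer. This lability, not the rings, is the real difficulty: the two centres must be set late, as a pair, and must not meet base afterwards. Ring C2 is the electrophilic position of a pyranone, so the polar union (enolate plus pyranone electrophile) is base-mediated and cannot hold the configuration; the C6 alkyl groups carry vinylogously acidic α-CH2 groups that a strong base removes before any ring C–H. The key step exploits that C2'–C2(ring B) and C4'–C2(ring A) are bonds between an sp3 carbon α to a ketone and an sp2 ring carbon, which radical nickel catalysis can make from a racemic α-bromoketone without base, and that the two centres are constitutional copies, so one chiral catalyst can set both in the same sense. Both rings share the 3,5-dimethyl-4-pyranone core, so one doubly C–H-functionalised building block serves both.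

## Logic of the disconnections

18 is cut at the bond between C2' and C2 of ring B, giving 16 and 17 (17 is made in the flask from 13). In one sentence, the route is the stereoconvergent nickel-catalysed arylation of 16 by 17. The cut is made here because it forms the last C–C bond and the second labile stereocentre in one base-free operation, from a bromide whose own configuration does not matter. The gain is that a finished ring is joined to the chain with no carbinol detour and no protecting group. The demand on the forward step is catalyst control over the new centre without epimerisation of the centre already present.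

16 is cut in the same way at the bond between C4' and C2 of ring A, giving 14 and 15 (15 is made in the flask from 11). This reduces the whole chain to a five-carbon dihalide that carries both future stereocentres as a stereorandom mixture. The demand is mono-arylation of a reagent with two equal C–Br bonds, met by using 14 in excess.

11 and 13 are cut at the C6–alkyl bond, giving 9 together with 10 or 12. The alkyl groups are put on last because their lateral protons would otherwise be removed in preference to any ring C–H. The gain is one common precursor for both rings. The demand is coupling at C–I with C–Br left intact for the later zinc insertion.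

9 is cut at its C–Br and C–I bonds back to 5 (through 8, 7 and 6). 5 has only two ring C–H bonds, both next to the ring oxygen, and no laterally acidic protons, so two successive ring zincations are unambiguous. The demand is that the two halogens are introduced one after the other without scrambling.

5 is cut at the O1–C2 bond and at the C5–C6 bond, giving 3 and a formyl unit (through 4); 3 is cut in the same way to 1 (through 2). Both are formylations of an ethyl ketone followed by O-alkylation or ring closure, and both lead back to a bulk ketone.

## Other disconnections considered

Alternative 1: This is the first plan that comes to mind. Both rings are cut at their O1–C bonds and the chain is built by iterated auxiliary-controlled aldol reactions, with C3' carried as a silyl-protected carbinol. The forward key step is acid-mediated double cyclodehydration of the open-chain bis-triketone A1, followed by desilylation to the carbinol A2 and a final Dess–Martin oxidation. It is reliable in type, but about six C–C bond-forming events, repeated oxidation-state changes and protecting groups give a linear sequence of well over a dozen steps. The two methine centres are set early and carried through β-silyloxy ketone stages that are open to elimination and retro-aldol cleavage, and a carbinol stereocentre is made with care only to be destroyed. The chosen plan sets the same two centres in the last two steps of a seven-step route.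

Alternative 2: The cut is at the C2'–C3' bond, between a methine and the carbonyl. The forward key step is a vinylogous aldol addition of laterally deprotonated A3 (LiN(SiMe3)2) to the aldehyde A4, then oxidation of the carbinol A2. The ground against it is mechanistic. A4 is a vinylogous β-oxo aldehyde and would be enolised and racemised by the basic dienolate. The new methine centre arises from a planar dienolate under substrate control only, and the required like relationship between the two methines is not what simple diastereoselection guarantees. Lateral deprotonation also cannot tell an ethyl from a pentyl group, so A4 has no short selective access. The chosen plan forms the ring–chain bonds instead and needs no base once a centre exists.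

Alternative 3: No skeletal bond is cut stereoselectively; the stereorandom ketone A5 is assembled by any non-selective union and the stereochemistry is corrected afterwards. The forward key step is a dynamic kinetic asymmetric transfer hydrogenation (RuCl(p-cymene)(TsDPEN), HCO2H/Et3N) that would reduce only the R,R isomer from the equilibrating mixture to the carbinol A2, followed by re-oxidation. The ground against it is structural: the two ketone substituents are nearly identical branched groups, so the catalyst has no aryl/alkyl contrast to read and must select purely by matched kinetics among three interconverting isomers. It also adds two redox steps. The chosen plan sets configuration in the bond-forming event with a catalyst class designed for α-keto radicals.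

Key step: step 7

Assumption: the sense of induction of the nickel/pybox catalyst on these substrates must be assigned on 16; the route is written for the ligand antipode that delivers the R centre, and the same antipode is used in steps 6 and 7. The pybox ligand meant is 2,6-bis[(4R,5S)-4,5-diphenyl-4,5-dihydro-1,3-oxazol-2-yl]pyridine or its enantiomer. TMP stands for 2,2,6,6-tetramethylpiperidin-1-yl.

## Steps

Step 1
Reactants: 1 pentan-3-one
Product: 3 (1E)-1-methoxy-2-methylpent-1-en-3-one, via sodium enolate 2 (not isolated)
Conditions: NaOMe, HCO2Me, Et2O, 0 °C to rt; then Me2SO4, DMF, 0 °C to rt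
Reagents that add atoms: methyl formate COC=O; dimethyl sulfate COS(=O)(=O)OC
Why: Crossed Claisen formylation of the ketone, driven by formation of the sodium salt of the β-oxo aldehyde, followed by O-methylation of that salt with a hard methylating agent; the enol ether geometry is irrelevant for step 2.

Step 2
Reactants: 3 (1E)-1-methoxy-2-methylpent-1-en-3-one
Product: 5 3,5-dimethyl-4H-pyran-4-one, via sodium dienolate 4 (not isolated)
Conditions: NaOMe, HCO2Me, THF, 0 °C to rt; then HCl (aq.), MeOH, 50 °C
Reagents that add atoms: methyl formate COC=O
Why: A second Claisen formylation at the only remaining enolisable position (the α'-CH2), then acid-mediated 6-endo addition of the enol oxygen to the methoxyvinyl ketone terminus with loss of methanol, which gives the aromatic 4-pyranone.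

Step 3
Reactants: 5 3,5-dimethyl-4H-pyran-4-one
Product: 9 2-bromo-6-iodo-3,5-dimethyl-4H-pyran-4-one, via pyranonylzinc chloride 6 (not isolated), via bromopyranone 7 (not isolated), via bromopyranonylzinc chloride 8 (not isolated)
Conditions: (TMP)ZnCl·LiCl (1.1 equiv), THF, 25 °C; BrCl2C–CCl2Br (1.0 equiv), 0 °C; then (TMP)ZnCl·LiCl (1.2 equiv), 25 °C; I2, 0 °C
Reagents that add atoms: 1,2-dibromo-1,1,2,2-tetrachloroethane BrC(Cl)(Cl)C(Cl)(Cl)Br; iodine II
Why: Directed C–H zincation with a hindered zinc amide, as known for the C–H next to the ring oxygen of chromone-type 4-pyranones, followed by electrophilic halogenation of the arylzinc. C2–H and C6–H are the only acidic protons of 5 (the C3/C5 methyls are not vinylogously activated), so the two rounds place bromine and iodine on the two α-positions without lateral metalation.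

Step 4
Reactants: 9 2-bromo-6-iodo-3,5-dimethyl-4H-pyran-4-one; 10 ethylzinc bromide
Product: 11 2-bromo-6-ethyl-3,5-dimethyl-4H-pyran-4-one
Conditions: PdCl2(dppf) (3 mol %), 10 (1.05 equiv), THF, 0 °C to rt
Reagents that add atoms: none
Why: Negishi coupling of a primary alkylzinc halide; oxidative addition of zerovalent palladium into C–I is faster than into C–Br, and the wide-bite-angle diphosphine suppresses β-hydride elimination, so the bromide is kept for step 6.

Step 5
Reactants: 9 2-bromo-6-iodo-3,5-dimethyl-4H-pyran-4-one; 12 pentylzinc bromide
Product: 13 2-bromo-3,5-dimethyl-6-pentyl-4H-pyran-4-one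
Conditions: PdCl2(dppf) (3 mol %), 12 (1.05 equiv), THF, 0 °C to rt
Reagents that add atoms: none
Why: The same iodide-selective Negishi alkylation as in step 4, with the pentyl donor.

Step 6
Reactants: 11 2-bromo-6-ethyl-3,5-dimethyl-4H-pyran-4-one; 14 2,4-dibromopentan-3-one (commercial mixture of racemic and meso forms)
Product: 16 2-[(2R)-4-bromo-3-oxopentan-2-yl]-6-ethyl-3,5-dimethyl-4H-pyran-4-one (both epimers at the bromine-bearing carbon), via pyranonylzinc bromide 15 (not isolated)
Conditions: Zn dust, LiCl, THF, 25 °C, decant from excess Zn; then 14 (3 equiv), NiCl2(dme) (10 mol %), pybox ligand (13 mol %), glyme/THF, −30 °C; pH 7 buffer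
Reagents that add atoms: none
Why: LiCl-assisted zinc insertion into the activated β-bromo-enone C–Br bond, then stereoconvergent nickel/pybox Negishi α-arylation of a racemic α-bromoketone. Both diastereomers of 14 pass through the same planar α-keto radical, and the ligand fixes the new ring A methine as R. The excess of 14 limits double arylation, and the untouched C–Br carbon may stay an epimer mixture because step 7 erases it.

Step 7
Reactants: 13 2-bromo-3,5-dimethyl-6-pentyl-4H-pyran-4-one; 16 2-[(2R)-4-bromo-3-oxopentan-2-yl]-6-ethyl-3,5-dimethyl-4H-pyran-4-one
Product: 18 2-[(2R,4R)-4-(6-ethyl-3,5-dimethyl-4-oxo-4H-pyran-2-yl)-3-oxopentan-2-yl]-3,5-dimethyl-6-pentyl-4H-pyran-4-one, via pyranonylzinc bromide 17 (not isolated)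
Conditions: Zn dust, LiCl, THF, 25 °C, decant from excess Zn; then 16 (1.0 equiv), 17 (1.3 equiv), NiCl2(dme) (10 mol %), pybox ligand (13 mol %, same antipode as step 6), glyme/THF, −30 °C; pH 7 buffer, rapid chromatography on neutral silica
Reagents that add atoms: none
Why: Stereoconvergent nickel-catalysed Negishi α-arylation of a racemic α-bromoketone, the closest known reaction type being the nickel/pybox coupling of racemic α-bromoketones with arylzinc halides. Transmetalation of 17 gives a pybox-bound monovalent arylnickel species that abstracts bromine from 16; the α-keto radical formed is planar, so both C–Br epimers of 16 are funnelled into one intermediate. Capture of the radical by the divalent arylnickel bromide and reductive elimination from the trivalent aryl(alkyl)nickel complex forge the C2'–C2(ring B) bond and return monovalent nickel. No ring is closed; the step joins the finished ring B to the chain. The new C2' centre is set by the chiral ligand (catalyst control), and because the same ligand antipode is used as in step 6 and the two arylation sites are constitutionally alike, it is expected to come out R like C4'. The step needs catalyst control to dominate the 1,3-influence of the existing C4' centre and needs both doubly activated methine C–H bonds to stay untouched; the base-free medium, the low Brønsted basicity of an arylzinc halide at −30 °C and the buffered work-up are what secure this. Material of the wrong sense from either coupling ends mostly as the meso-like R,S diastereomer, which chromatography removes, so the enantiopurity of 18 should exceed that of 16. Only the C(sp3)–Br bond is activated, the pyranone carbonyls and the ketone being inert to arylzinc halides.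

## Compound list

1 | pentan-3-one | CCC(=O)CC | starting material
2 | sodium 2-methyl-3-oxopent-1-en-1-olate | CCC(=O)C(C)=C[O-].[Na+] | intermediate
3 | (1E)-1-methoxy-2-methylpent-1-en-3-one | CCC(=O)/C(C)=C/OC | intermediate
4 | sodium (4E)-5-methoxy-2,4-dimethyl-3-oxopenta-1,4-dien-1-olate | CO/C=C(C)/C(=O)C(C)=C[O-].[Na+] | intermediate
5 | 3,5-dimethyl-4H-pyran-4-one | Cc1cocc(C)c1=O | intermediate
6 | (3,5-dimethyl-4-oxo-4H-pyran-2-yl)zinc chloride (LiCl complex) | Cc1coc([Zn]Cl)c(C)c1=O | intermediate
7 | 2-bromo-3,5-dimethyl-4H-pyran-4-one | Cc1coc(Br)c(C)c1=O | intermediate
8 | (6-bromo-3,5-dimethyl-4-oxo-4H-pyran-2-yl)zinc chloride (LiCl complex) | Cc1c(Br)oc([Zn]Cl)c(C)c1=O | intermediate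
9 | 2-bromo-6-iodo-3,5-dimethyl-4H-pyran-4-one | Cc1c(Br)oc(I)c(C)c1=O | intermediate
10 | ethylzinc bromide | CC[Zn]Br | starting material
11 | 2-bromo-6-ethyl-3,5-dimethyl-4H-pyran-4-one | CCc1oc(Br)c(C)c(=O)c1C | intermediate
12 | pentylzinc bromide | CCCCC[Zn]Br | starting material
13 | 2-bromo-3,5-dimethyl-6-pentyl-4H-pyran-4-one | CCCCCc1oc(Br)c(C)c(=O)c1C | intermediate
14 | 2,4-dibromopentan-3-one (mixture of diastereomers) | CC(Br)C(=O)C(C)Br | starting material
15 | (6-ethyl-3,5-dimethyl-4-oxo-4H-pyran-2-yl)zinc bromide (LiCl complex) | CCc1oc([Zn]Br)c(C)c(=O)c1C | intermediate
16 | 2-[(2R)-4-bromo-3-oxopentan-2-yl]-6-ethyl-3,5-dimethyl-4H-pyran-4-one (epimers at C–Br) | CC(Br)C(=O)[C@H](C)c1oc(CC)c(C)c(=O)c1C | intermediate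
17 | (3,5-dimethyl-4-oxo-6-pentyl-4H-pyran-2-yl)zinc bromide (LiCl complex) | CCCCCc1oc([Zn]Br)c(C)c(=O)c1C | intermediate
18 | 2-[(2R,4R)-4-(6-ethyl-3,5-dimethyl-4-oxo-4H-pyran-2-yl)-3-oxopentan-2-yl]-3,5-dimethyl-6-pentyl-4H-pyran-4-one | CCCCCc1oc([C@@H](C)C(=O)[C@H](C)c2oc(CC)c(C)c(=O)c2C)c(C)c(=O)c1C | target

Total step count: 7. Longest linear sequence: 6 steps (steps 1, 2, 3, 4, 6, 7); step 5 is the side branch.

## Least certain steps

Step 7 (key step). The most likely failure is slow aryl transfer from the electron-poor pyranonylzinc, which carries a methyl group next to the C–Zn bond, to nickel. The α-keto radical would then be reduced instead of arylated, and the catalyst would lose control against the neighbouring methine centre. Slow epimerisation through a zinc enolate of the doubly activated C–H is also possible, since the known couplings of this type use less hindered arylzincs and less acidic products. The fallback gives up asymmetric induction in the bond formation. It sets out from 16 (with 17 from 13) and comes back at 18. The two are coupled with an achiral catalyst (NiCl2(dme), 2,2'-bipyridine, THF, rt) to the stereoisomer mixture of 18, 2-[4-(6-ethyl-3,5-dimethyl-4-oxo-4H-pyran-2-yl)-3-oxopentan-2-yl]-3,5-dimethyl-6-pentyl-4H-pyran-4-one F1. The R,R isomer 18 is then separated by preparative chromatography on a chiral stationary phase, and the unwanted isomers are re-equilibrated to F1 with catalytic DBU and recycled, which the lability of the two centres allows.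

Step 6. The most likely failure is loss of the second bromine. The dibromide offers two equal C–Br bonds, so double arylation competes, and a nickel or zinc enolate formed at one carbon can expel the bromide on the other (1,3-elimination towards a cyclopropanone or oxyallyl species). The fallback uses a differentiated dihalide. It sets out from 11 (as 15) and comes back at 16. Commercial 2-chloropentan-3-one F2 is brominated at the unsubstituted α-carbon (Br2, CH2Cl2, catalytic HBr) to 2-bromo-4-chloropentan-3-one F3. Under the conditions of step 6 only the C–Br bond of F3 is activated, and the coupling with 15 gives 2-[(2R)-4-chloro-3-oxopentan-2-yl]-6-ethyl-3,5-dimethyl-4H-pyran-4-one F4. Finkelstein-type halide exchange (LiBr, butan-2-one, rt) then gives 16.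

Step 3. The most likely failure is halogen scrambling in the one-pot sequence: the second metalation may be incomplete, or residual brominating agent or halide exchange at the vinylogous acyl halide carbon may give dibromo, diiodo and mixed products that cannot be separated. The fallback replaces halogen differentiation by symmetry. It sets out from 5 and comes back at 16 and 18. 5 is zincated and iodinated twice, through 6, 2-iodo-3,5-dimethyl-4H-pyran-4-one F5 and (6-iodo-3,5-dimethyl-4-oxo-4H-pyran-2-yl)zinc chloride F6, to 2,6-diiodo-3,5-dimethyl-4H-pyran-4-one F7. F7 is used in excess (recovered) and mono-alkylated with 10 or 12 under PdCl2(dppf) to 6-ethyl-2-iodo-3,5-dimethyl-4H-pyran-4-one F8 or 2-iodo-3,5-dimethyl-6-pentyl-4H-pyran-4-one F9. Zinc insertion then gives (6-ethyl-3,5-dimethyl-4-oxo-4H-pyran-2-yl)zinc iodide F10 and (3,5-dimethyl-4-oxo-6-pentyl-4H-pyran-2-yl)zinc iodide F11, which take the places of 15 and 17 in steps 6 and 7.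

## Further compounds

F1 | step 7 | 2-[4-(6-ethyl-3,5-dimethyl-4-oxo-4H-pyran-2-yl)-3-oxopentan-2-yl]-3,5-dimethyl-6-pentyl-4H-pyran-4-one (mixture of stereoisomers) | CCCCCc1oc(C(C)C(=O)C(C)c2oc(CC)c(C)c(=O)c2C)c(C)c(=O)c1C
F2 | step 6 | 2-chloropentan-3-one | CCC(=O)C(C)Cl
F3 | step 6 | 2-bromo-4-chloropentan-3-one | CC(Br)C(=O)C(C)Cl
F4 | step 6 | 2-[(2R)-4-chloro-3-oxopentan-2-yl]-6-ethyl-3,5-dimethyl-4H-pyran-4-one (epimers at C–Cl) | CC(Cl)C(=O)[C@H](C)c1oc(CC)c(C)c(=O)c1C
F5 | step 3 | 2-iodo-3,5-dimethyl-4H-pyran-4-one | Cc1coc(I)c(C)c1=O
F6 | step 3 | (6-iodo-3,5-dimethyl-4-oxo-4H-pyran-2-yl)zinc chloride | Cc1c(I)oc([Zn]Cl)c(C)c1=O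
F7 | step 3 | 2,6-diiodo-3,5-dimethyl-4H-pyran-4-one | Cc1c(I)oc(I)c(C)c1=O
F8 | step 3 | 6-ethyl-2-iodo-3,5-dimethyl-4H-pyran-4-one | CCc1oc(I)c(C)c(=O)c1C
F9 | step 3 | 2-iodo-3,5-dimethyl-6-pentyl-4H-pyran-4-one | CCCCCc1oc(I)c(C)c(=O)c1C
F10 | step 3 | (6-ethyl-3,5-dimethyl-4-oxo-4H-pyran-2-yl)zinc iodide | CCc1oc([Zn]I)c(C)c(=O)c1C
F11 | step 3 | (3,5-dimethyl-4-oxo-6-pentyl-4H-pyran-2-yl)zinc iodide | CCCCCc1oc([Zn]I)c(C)c(=O)c1C
A1 | alternative 1 | (8S,10S)-9-{[tert-butyl(dimethyl)silyl]oxy}-4,6,8,10,12,14-hexamethylicosane-3,5,7,11,13,15-hexone (other centres unspecified) | CCCCCC(=O)C(C)C(=O)C(C)C(=O)[C@@H](C)C(O[Si](C)(C)C(C)(C)C)[C@H](C)C(=O)C(C)C(=O)C(C)C(=O)CC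
A2 | alternative 1 | 2-[(2S,4S)-4-(6-ethyl-3,5-dimethyl-4-oxo-4H-pyran-2-yl)-3-hydroxypentan-2-yl]-3,5-dimethyl-6-pentyl-4H-pyran-4-one (either carbinol epimer) | CCCCCc1oc([C@@H](C)C(O)[C@H](C)c2oc(CC)c(C)c(=O)c2C)c(C)c(=O)c1C
A3 | alternative 2 | 2,6-diethyl-3,5-dimethyl-4H-pyran-4-one | CCc1oc(CC)c(C)c(=O)c1C
A4 | alternative 2 | (2R)-2-(3,5-dimethyl-4-oxo-6-pentyl-4H-pyran-2-yl)propanal | CCCCCc1oc([C@@H](C)C=O)c(C)c(=O)c1C
A5 | alternative 3 | 2-[4-(6-ethyl-3,5-dimethyl-4-oxo-4H-pyran-2-yl)-3-oxopentan-2-yl]-3,5-dimethyl-6-pentyl-4H-pyran-4-one (mixture of stereoisomers) | CCCCCc1oc(C(C)C(=O)C(C)c2oc(CC)c(C)c(=O)c2C)c(C)c(=O)c1C
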